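**Retrosynthetic overview**

1. Ring atoms: C1 (ketone), C2 (bears CH2OH), C3, C4, C5 (quaternary), C6 (enol ester arm), C7 (acetonyl arm). The strategy rests on the 1,4-diketone C1(=O)–C7–CH2–C(=O)CH3 that spans C7 of the cycloheptenone: cutting C1–C7 gives an acyl radical at C1 and an (E)-enone whose β-carbon is C7.
2. The open-chain precursor is a (Z)-α,β-unsaturated phenyl selenoester; its C1–C3 unit comes from a Z-selective phosphonate olefination and the enone from a Wittig reaction, both on one 1,5-dialdehyde.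
3. C5 and C6 come from an enantioselective Ireland–Claisen rearrangement of geranyl 4,4-dimethoxybutanoate; the vinyl group left on C5 is hydroborated to the C4–C3 unit.
4. The cycloheptenone is the only ring; it is closed by the 7-exo acyl radical cyclisation after all acyclic stereocentres are in place.
5. End game: acetal to aldehyde, (E)-enol senecioate, desilylation, Schenck ene reaction for the allylic hydroperoxide.

Key step: step 12

Assumption (sense of induction in step 3): the (4R,5R)-diazaborolidine is taken to deliver the (2R,3S) acid; if the opposite sense is found, its (4S,5S) enantiomer is used with no other change.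

Remark: the C2 hydroxymethyl group is carried as its TIPS ether, because this unit can be introduced in one step from commercial (chloromethoxy)tri(propan-2-yl)silane.

**Route**

Step 1
Reactants: 1 methyl 4,4-dimethoxybutanoate
Product: 2 4,4-dimethoxybutanoic acid
Conditions: LiOH·H2O, THF/H2O, rt; 1 M HCl to pH 4 at 0 °C
Reagents that add atoms: LiOH, [Li+].[OH-]
Why: Ester saponification, in which the dimethyl acetal is inert to base and survives the cold, weakly acidic work-up.

Step 2
Reactants: 2 4,4-dimethoxybutanoic acid; 3 geraniol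
Product: 4 geranyl 4,4-dimethoxybutanoate
Conditions: DCC, DMAP (cat.), CH2Cl2, 0 °C to rt
Reagents that add atoms: none
Why: Steglich esterification joins the primary allylic alcohol and the acid under neutral conditions that leave the acetal and the (E)-alkene untouched.

Step 3
Reactants: 4 geranyl 4,4-dimethoxybutanoate
Product: 6 (2R,3S)-2-(2,2-dimethoxyethyl)-3-ethenyl-3,7-dimethyloct-6-enoic acid, via boron ketene acetal 5 (not isolated)
Conditions: (4R,5R)-2-bromo-4,5-diphenyl-1,3-bis[3,5-bis(trifluoromethyl)phenylsulfonyl]-1,3,2-diazaborolidine (1.1 equiv), iPr2NEt, CH2Cl2, −78 °C; then 4 °C to rt, several days; aqueous work-up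
Reagents that add atoms: none
Why: Enantioselective Ireland–Claisen rearrangement through a chiral boron ketene acetal, in which the hindered amine in CH2Cl2 should give the Z(O) enolate (side chain cis to O–B), the chair transition state with the homoprenyl group equatorial and the methyl axial sets C5 and C6 in the required syn relation, the sulfonamide ligand selects the enolate face, and the bulky B–Br reagent is consumed by enolisation at −78 °C before it can ionise the acetal.

Step 4
Reactants: 6 (2R,3S)-2-(2,2-dimethoxyethyl)-3-ethenyl-3,7-dimethyloct-6-enoic acid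
Product: 7 (2R,3S)-2-(2,2-dimethoxyethyl)-3-ethenyl-3,7-dimethyloct-6-en-1-ol
Conditions: LiAlH4, THF, 0 °C to rt
Reagents that add atoms: none
Why: Hydride reduction of the carboxylic acid to the primary alcohol, which touches neither the alkenes nor the acetal nor the two stereocentres.

Step 5
Reactants: 7 (2R,3S)-2-(2,2-dimethoxyethyl)-3-ethenyl-3,7-dimethyloct-6-en-1-ol
Product: 9 (2R,3S)-2-(2,2-dimethoxyethyl)-3-methyl-3-(4-methylpent-3-en-1-yl)pentane-1,5-diol, via bis(9-BBN) adduct 8 (not isolated)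
Conditions: 9-borabicyclo[3.3.1]nonane (2.5 equiv), THF, 0 to 40 °C; then NaOH, H2O2, 0 °C to rt
Reagents that add atoms: hydrogen peroxide, OO
Why: Hydroboration–oxidation, in which 9-borabicyclo[3.3.1]nonane adds to the monosubstituted vinyl group far faster than to the trisubstituted alkene and places boron on the terminal carbon, so that oxidation gives the C3 primary alcohol.

Step 6
Reactants: 9 (2R,3S)-2-(2,2-dimethoxyethyl)-3-methyl-3-(4-methylpent-3-en-1-yl)pentane-1,5-diol
Product: 10 (2R,3S)-2-(2,2-dimethoxyethyl)-3-methyl-3-(4-methylpent-3-en-1-yl)pentanedial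
Conditions: (COCl)2, DMSO, CH2Cl2, −78 °C; Et3N, −78 to 0 °C
Reagents that add atoms: none
Why: Swern oxidation activates both hydroxyls before base is added, so the 1,5-dialdehyde forms without the lactol-to-lactone over-oxidation typical of 1,5-diols, and the α-stereocentre next to the quaternary carbon is too hindered to epimerise at low temperature.

Step 7
Reactants: 11 methyl 2-[bis(2,2,2-trifluoroethoxy)phosphoryl]acetate; 12 (chloromethoxy)tri(propan-2-yl)silane
Product: 13 methyl 2-[bis(2,2,2-trifluoroethoxy)phosphoryl]-3-{[tri(propan-2-yl)silyl]oxy}propanoate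
Conditions: NaH (1.0 equiv), THF, 0 °C; then 12, 0 °C to rt
Reagents that add atoms: none
Why: C-alkylation of the stabilised sodium phosphonoacetate carbanion by the reactive α-chloro ether (SN2 alkylation) installs the silyl-protected hydroxymethyl group in one operation.

Step 8
Reactants: 10 (2R,3S)-2-(2,2-dimethoxyethyl)-3-methyl-3-(4-methylpent-3-en-1-yl)pentanedial; 13 methyl 2-[bis(2,2,2-trifluoroethoxy)phosphoryl]-3-{[tri(propan-2-yl)silyl]oxy}propanoate
Product: 14 methyl (2Z,5S,6R)-6-formyl-8,8-dimethoxy-5-methyl-5-(4-methylpent-3-en-1-yl)-2-({[tri(propan-2-yl)silyl]oxy}methyl)oct-2-enoate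
Conditions: 13 (1.05 equiv), KN(SiMe3)2, 18-crown-6, THF, −78 °C; then 10, −78 °C
Reagents that add atoms: none
Why: Still–Gennari variant of the Horner–Wadsworth–Emmons olefination, in which the bulky dissociated phosphonate anion should react at −78 °C only with the unhindered CH2–CHO aldehyde and not with the α-branched aldehyde on C6, and the trifluoroethyl phosphonate gives the Z-enoate (C4 cis to the ester) under kinetic control.

Step 9
Reactants: 14 methyl (2Z,5S,6R)-6-formyl-8,8-dimethoxy-5-methyl-5-(4-methylpent-3-en-1-yl)-2-({[tri(propan-2-yl)silyl]oxy}methyl)oct-2-enoate; 15 1-(triphenylphosphoranylidene)propan-2-one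
Product: 16 methyl (2Z,5S,6S,7E)-6-(2,2-dimethoxyethyl)-5-methyl-5-(4-methylpent-3-en-1-yl)-9-oxo-2-({[tri(propan-2-yl)silyl]oxy}methyl)deca-2,7-dienoate
Conditions: toluene, 90 °C
Reagents that add atoms: none
Why: Wittig olefination with a stabilised ylide gives the (E)-enone under neutral conditions that should neither epimerise C6 nor isomerise the Z-enoate.

Step 10
Reactants: 16 methyl (2Z,5S,6S,7E)-6-(2,2-dimethoxyethyl)-5-methyl-5-(4-methylpent-3-en-1-yl)-9-oxo-2-({[tri(propan-2-yl)silyl]oxy}methyl)deca-2,7-dienoate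
Product: 17 (2Z,5S,6S,7E)-6-(2,2-dimethoxyethyl)-5-methyl-5-(4-methylpent-3-en-1-yl)-9-oxo-2-({[tri(propan-2-yl)silyl]oxy}methyl)deca-2,7-dienoic acid
Conditions: Me3SnOH, 1,2-dichloroethane, 80 °C; cold dilute KHSO4 wash
Reagents that add atoms: Me3SnOH, C[Sn](C)(C)O
Why: Ester hydrolysis with Me3SnOH is close to neutral and should leave the enone, the acetal, the silyl ether and both alkene geometries intact.

Step 11
Reactants: 17 (2Z,5S,6S,7E)-6-(2,2-dimethoxyethyl)-5-methyl-5-(4-methylpent-3-en-1-yl)-9-oxo-2-({[tri(propan-2-yl)silyl]oxy}methyl)deca-2,7-dienoic acid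
Product: 18 Se-phenyl (2Z,5S,6S,7E)-6-(2,2-dimethoxyethyl)-5-methyl-5-(4-methylpent-3-en-1-yl)-9-oxo-2-({[tri(propan-2-yl)silyl]oxy}methyl)deca-2,7-dieneselenoate
Conditions: N-(phenylseleno)phthalimide, Bu3P (premixed), CH2Cl2, −30 °C; then 17, −30 to 0 °C
Reagents that add atoms: N-(phenylseleno)phthalimide, O=C1c2ccccc2C(=O)N1[Se]c1ccccc1
Why: Selenoester formation through an acyloxyphosphonium ion that is attacked by phenylselenide, with the phosphine consumed by the selenium reagent before the substrate is added so that no free phosphine meets the enone or the enoate.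

Step 12
Reactants: 18 Se-phenyl (2Z,5S,6S,7E)-6-(2,2-dimethoxyethyl)-5-methyl-5-(4-methylpent-3-en-1-yl)-9-oxo-2-({[tri(propan-2-yl)silyl]oxy}methyl)deca-2,7-dieneselenoate
Product: 19 (5S,6S,7S)-6-(2,2-dimethoxyethyl)-5-methyl-5-(4-methylpent-3-en-1-yl)-7-(2-oxopropyl)-2-({[tri(propan-2-yl)silyl]oxy}methyl)cyclohept-2-en-1-one
Conditions: (Me3Si)3SiH (1.3 equiv), AIBN (0.2 equiv), added by syringe pump over 8 h to 18 in benzene (0.005 M), 80 °C
Reagents that add atoms: none
Why: The silyl radical abstracts the phenylseleno group to give the α,β-unsaturated acyl σ-radical at C1, which adds to C7, the β-carbon of the (E)-enone, and the α-keto radical left on the acetonyl CH2 takes hydrogen from the silane; the closest known reaction type is the acyl radical cyclisation of a phenyl selenoester onto an electron-poor alkene. The cycloheptenone, the only ring, closes in the 7-exo-trig mode, helped by the quaternary C5 and by the Z-alkene, which already holds C1 and C4 on the same side. The new stereocentre C7 is controlled by C6: with the C6–H bond near the enone plane (allylic strain) the tether through C5 reaches one face only, which places the acetonyl arm trans to the dimethoxyethyl arm, and because C7 is α to the ketone it stays open to correction by base equilibration toward the less crowded trans isomer. The selectivity needed is bond formation at C1 rather than 5-exo closure from C3 through the ketenyl-radical form of the same intermediate, and rather than simple reduction. The acceptor secures it, since the nucleophilic acyl radical is polarity-matched with the enone whereas the delocalised C3-centred ketenyl radical is not nucleophilic and is mismatched, and the slow hydrogen donor at high dilution gives the ring closure time. Decarbonylation is negligible for a vinylic acyl radical, and the electron-rich homoprenyl alkene is not attacked.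

Step 13
Reactants: 19 (5S,6S,7S)-6-(2,2-dimethoxyethyl)-5-methyl-5-(4-methylpent-3-en-1-yl)-7-(2-oxopropyl)-2-({[tri(propan-2-yl)silyl]oxy}methyl)cyclohept-2-en-1-one
Product: 20 (5S,6S,7S)-5-methyl-5-(4-methylpent-3-en-1-yl)-6-(2-oxoethyl)-7-(2-oxopropyl)-2-({[tri(propan-2-yl)silyl]oxy}methyl)cyclohept-2-en-1-one
Conditions: pyridinium p-toluenesulfonate (0.3 equiv), acetone/H2O 9:1, 45 °C
Reagents that add atoms: water, O
Why: Acid-catalysed acetal hydrolysis frees the C6 aldehyde under conditions weak enough to spare the primary TIPS ether, the 1,4-diketone and the C7 configuration.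

Step 14
Reactants: 20 (5S,6S,7S)-5-methyl-5-(4-methylpent-3-en-1-yl)-6-(2-oxoethyl)-7-(2-oxopropyl)-2-({[tri(propan-2-yl)silyl]oxy}methyl)cyclohept-2-en-1-one
Product: 21 (5S,6S,7S)-5-methyl-6-[(E)-2-(3-methylbut-2-enoyloxy)ethenyl]-5-(4-methylpent-3-en-1-yl)-7-(2-oxopropyl)-2-({[tri(propan-2-yl)silyl]oxy}methyl)cyclohept-2-en-1-one
Conditions: 3-methylbut-2-enoic acid (6 equiv), DCC (3 equiv), CH2Cl2, 0 °C (anhydride formed in the flask); then 20, Et3N, DMAP, rt
Reagents that add atoms: 3-methylbut-2-enoic anhydride, CC(C)=CC(=O)OC(=O)C=C(C)C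
Why: Enol esterification of an aldehyde with an anhydride, Et3N and DMAP, in which the aldehyde α-CH2 should enolise faster than either ketone and O-acylation should favour the (E)-enol ester because the bulky C6 avoids the acyloxy group, any Z isomer being removed by chromatography.

Step 15
Reactants: 21 (5S,6S,7S)-5-methyl-6-[(E)-2-(3-methylbut-2-enoyloxy)ethenyl]-5-(4-methylpent-3-en-1-yl)-7-(2-oxopropyl)-2-({[tri(propan-2-yl)silyl]oxy}methyl)cyclohept-2-en-1-one
Product: 22 (5S,6S,7S)-2-(hydroxymethyl)-5-methyl-6-[(E)-2-(3-methylbut-2-enoyloxy)ethenyl]-5-(4-methylpent-3-en-1-yl)-7-(2-oxopropyl)cyclohept-2-en-1-one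
Conditions: HF·pyridine, pyridine, THF, 0 °C to rt
Reagents that add atoms: none
Why: Fluoride-mediated desilylation under buffered conditions should free the primary allylic alcohol without cleaving the enol ester or the senecioate and without epimerising C7.

Step 16
Reactants: 22 (5S,6S,7S)-2-(hydroxymethyl)-5-methyl-6-[(E)-2-(3-methylbut-2-enoyloxy)ethenyl]-5-(4-methylpent-3-en-1-yl)-7-(2-oxopropyl)cyclohept-2-en-1-one
Product: 23 (5S,6S,7S)-5-[(3S)-3-hydroperoxy-4-methylpent-4-en-1-yl]-2-(hydroxymethyl)-5-methyl-6-[(E)-2-(3-methylbut-2-enoyloxy)ethenyl]-7-(2-oxopropyl)cyclohept-2-en-1-one (CNP0216745.1)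
Conditions: O2, tetraphenylporphyrin (cat.), visible light, CH2Cl2, 0 °C, partial conversion; preparative HPLC
Reagents that add atoms: dioxygen, O=O
Why: Schenck ene reaction, in which singlet oxygen attacks only the electron-rich trisubstituted homoprenyl alkene and abstraction of a methyl hydrogen gives the secondary allylic hydroperoxide with the isopropenyl group; the remote ring cannot control the new stereocentre, so the (3S) epimer has to be separated from its epimer and from the tertiary hydroperoxide regioisomer.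

**Compound list**

1 | methyl 4,4-dimethoxybutanoate | COC(=O)CCC(OC)OC | starting material
2 | 4,4-dimethoxybutanoic acid | OC(=O)CCC(OC)OC | intermediate
3 | geraniol, (2E)-3,7-dimethylocta-2,6-dien-1-ol | CC(C)=CCC/C(C)=C/CO | starting material
4 | geranyl 4,4-dimethoxybutanoate | CC(C)=CCC/C(C)=C/COC(=O)CCC(OC)OC | intermediate
5 | Z(O) boron ketene acetal of 4 (side chain cis to O–B; (4R,5R)-diazaborolidinyl on oxygen) | CC(C)=CCC/C(C)=C/CO/C(OB1N(S(=O)(=O)c2cc(C(F)(F)F)cc(C(F)(F)F)c2)[C@H](c2ccccc2)[C@H](N1S(=O)(=O)c1cc(C(F)(F)F)cc(C(F)(F)F)c1)c1ccccc1)=C/CC(OC)OC | intermediate (not isolated)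
6 | (2R,3S)-2-(2,2-dimethoxyethyl)-3-ethenyl-3,7-dimethyloct-6-enoic acid | CC(C)=CCC[C@@]([C@@H](CC(OC)OC)C(=O)O)(C)C=C | intermediate
7 | (2R,3S)-2-(2,2-dimethoxyethyl)-3-ethenyl-3,7-dimethyloct-6-en-1-ol | CC(C)=CCC[C@@]([C@@H](CC(OC)OC)CO)(C)C=C | intermediate
8 | bis(9-borabicyclo[3.3.1]nonan-9-yl) adduct of 7 (C-bound borane on the former vinyl terminus, O-bound borinate) | CC(C)=CCC[C@@]([C@@H](CC(OC)OC)COB1C2CCCC1CCC2)(C)CCB1C2CCCC1CCC2 | intermediate (not isolated)
9 | (2R,3S)-2-(2,2-dimethoxyethyl)-3-methyl-3-(4-methylpent-3-en-1-yl)pentane-1,5-diol | CC(C)=CCC[C@@]([C@@H](CC(OC)OC)CO)(C)CCO | intermediate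
10 | (2R,3S)-2-(2,2-dimethoxyethyl)-3-methyl-3-(4-methylpent-3-en-1-yl)pentanedial | CC(C)=CCC[C@@]([C@@H](CC(OC)OC)C=O)(C)CC=O | intermediate
11 | methyl 2-[bis(2,2,2-trifluoroethoxy)phosphoryl]acetate | COC(=O)CP(=O)(OCC(F)(F)F)OCC(F)(F)F | starting material
12 | (chloromethoxy)tri(propan-2-yl)silane | CC(C)[Si](OCCl)(C(C)C)C(C)C | starting material
13 | methyl 2-[bis(2,2,2-trifluoroethoxy)phosphoryl]-3-{[tri(propan-2-yl)silyl]oxy}propanoate (racemic) | COC(=O)C(CO[Si](C(C)C)(C(C)C)C(C)C)P(=O)(OCC(F)(F)F)OCC(F)(F)F | intermediate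
14 | methyl (2Z,5S,6R)-6-formyl-8,8-dimethoxy-5-methyl-5-(4-methylpent-3-en-1-yl)-2-({[tri(propan-2-yl)silyl]oxy}methyl)oct-2-enoate | CC(C)=CCC[C@@]([C@@H](CC(OC)OC)C=O)(C)C/C=C(/CO[Si](C(C)C)(C(C)C)C(C)C)C(=O)OC | intermediate
15 | 1-(triphenylphosphoranylidene)propan-2-one | CC(=O)C=P(c1ccccc1)(c1ccccc1)c1ccccc1 | starting material
16 | methyl (2Z,5S,6S,7E)-6-(2,2-dimethoxyethyl)-5-methyl-5-(4-methylpent-3-en-1-yl)-9-oxo-2-({[tri(propan-2-yl)silyl]oxy}methyl)deca-2,7-dienoate | CC(C)=CCC[C@@]([C@@H](CC(OC)OC)/C=C/C(C)=O)(C)C/C=C(/CO[Si](C(C)C)(C(C)C)C(C)C)C(=O)OC | intermediate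
17 | (2Z,5S,6S,7E)-6-(2,2-dimethoxyethyl)-5-methyl-5-(4-methylpent-3-en-1-yl)-9-oxo-2-({[tri(propan-2-yl)silyl]oxy}methyl)deca-2,7-dienoic acid | CC(C)=CCC[C@@]([C@@H](CC(OC)OC)/C=C/C(C)=O)(C)C/C=C(/CO[Si](C(C)C)(C(C)C)C(C)C)C(=O)O | intermediate
18 | Se-phenyl (2Z,5S,6S,7E)-6-(2,2-dimethoxyethyl)-5-methyl-5-(4-methylpent-3-en-1-yl)-9-oxo-2-({[tri(propan-2-yl)silyl]oxy}methyl)deca-2,7-dieneselenoate | CC(C)=CCC[C@@]([C@@H](CC(OC)OC)/C=C/C(C)=O)(C)C/C=C(/CO[Si](C(C)C)(C(C)C)C(C)C)C(=O)[Se]c1ccccc1 | intermediate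
19 | (5S,6S,7S)-6-(2,2-dimethoxyethyl)-5-methyl-5-(4-methylpent-3-en-1-yl)-7-(2-oxopropyl)-2-({[tri(propan-2-yl)silyl]oxy}methyl)cyclohept-2-en-1-one | CC(C)=CCC[C@@]1(C)CC=C(CO[Si](C(C)C)(C(C)C)C(C)C)C(=O)[C@@H](CC(C)=O)[C@@H]1CC(OC)OC | intermediate
20 | (5S,6S,7S)-5-methyl-5-(4-methylpent-3-en-1-yl)-6-(2-oxoethyl)-7-(2-oxopropyl)-2-({[tri(propan-2-yl)silyl]oxy}methyl)cyclohept-2-en-1-one | CC(C)=CCC[C@@]1(C)CC=C(CO[Si](C(C)C)(C(C)C)C(C)C)C(=O)[C@@H](CC(C)=O)[C@@H]1CC=O | intermediate
21 | (5S,6S,7S)-5-methyl-6-[(E)-2-(3-methylbut-2-enoyloxy)ethenyl]-5-(4-methylpent-3-en-1-yl)-7-(2-oxopropyl)-2-({[tri(propan-2-yl)silyl]oxy}methyl)cyclohept-2-en-1-one | CC(C)=CCC[C@@]1(C)CC=C(CO[Si](C(C)C)(C(C)C)C(C)C)C(=O)[C@@H](CC(C)=O)[C@@H]1/C=C/OC(=O)C=C(C)C | intermediate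
22 | (5S,6S,7S)-2-(hydroxymethyl)-5-methyl-6-[(E)-2-(3-methylbut-2-enoyloxy)ethenyl]-5-(4-methylpent-3-en-1-yl)-7-(2-oxopropyl)cyclohept-2-en-1-one | CC(C)=CCC[C@@]1(C)CC=C(CO)C(=O)[C@@H](CC(C)=O)[C@@H]1/C=C/OC(=O)C=C(C)C | intermediate
23 | (5S,6S,7S)-5-[(3S)-3-hydroperoxy-4-methylpent-4-en-1-yl]-2-(hydroxymethyl)-5-methyl-6-[(E)-2-(3-methylbut-2-enoyloxy)ethenyl]-7-(2-oxopropyl)cyclohept-2-en-1-one | C=C(C)[C@H](CC[C@@]1(C)CC=C(CO)C(=O)[C@@H](CC(C)=O)[C@@H]1/C=C/OC(=O)C=C(C)C)OO | target

**Step count**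

Total: 16 steps. Longest linear sequence: 15 steps (steps 1–6 and 8–16; step 7 is a one-step side branch).

**Steps most likely to fail**

Step 12 (radical ring closure). The unsaturated acyl radical may react through its ketenyl-radical form, closing a five-membered ring from C3 onto C7, or may be reduced before the slow 7-exo closure occurs. The fallback removes the C2=C3 alkene from the radical precursor and restores it afterwards; it sets out from dialdehyde 10 and comes back at 19. Methyl 3-{[tri(propan-2-yl)silyl]oxy}propanoate F1 (from methyl 3-hydroxypropanoate, iPr3SiCl and imidazole) is converted into its lithium enolate with LiN(iPr)2 at −78 °C and added to the unhindered aldehyde of 10. The aldolate is trapped with pivaloyl chloride to give the β-pivaloyloxy ester aldehyde F2 (mixture at C2 and C3). Wittig reaction with 15 gives the enone F3, Me3SnOH gives the acid F4, and N-(phenylseleno)phthalimide/Bu3P gives the saturated selenoester F5. (Me3Si)3SiH/AIBN then closes the ring through a saturated acyl radical, which has no ketenyl form, to the β-pivaloyloxy cycloheptanone F6. DBU eliminates pivalic acid across C2–C3 (E1cB) and returns the route to 19.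

Step 14 (enol senecioylation). Enolisation of the two ketones, an aldol closure between the aldehyde enolate and the acetonyl ketone, deconjugation of the senecioyl unit by the amine, or poor E/Z control may erode the step. The fallback avoids basic acylation and sets out from aldehyde 20. ZnCl2-catalysed addition of 3-methylbut-2-enoyl chloride across the aldehyde C=O, to which ketones do not respond, gives the 1-chloroalkyl ester F7. Dehydrochlorination with Et3N then gives the enol ester and rejoins the route at 21, any Z isomer being separated.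

Step 3 (boron-mediated Claisen rearrangement). The B–Br Lewis acid may ionise the dimethyl acetal before enolisation is complete, or enolate geometry and facial control may be eroded in this hindered quaternary-centre-forming case. The fallback gives up reagent control and sets out from ester 4. LiN(iPr)2 in THF/DMPU with Me3SiCl at −78 °C gives the silyl ketene acetal F8 with the same Z(O) geometry, which rearranges on warming and is hydrolysed on work-up to the racemic syn acid F9. Its mixed pivalic anhydride acylates lithiated (S)-4-benzyloxazolidin-2-one, the diastereomeric imides are separated by chromatography, and the (2R,3S) imide F10 is cleaved with LiOH/H2O2 to come back at acid 6.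

**Further compounds**

F1 | step 12 | methyl 3-{[tri(propan-2-yl)silyl]oxy}propanoate | COC(=O)CCO[Si](C(C)C)(C(C)C)C(C)C
F2 | step 12 | β-pivaloyloxy ester aldehyde: 2,3-dihydro-3-(2,2-dimethylpropanoyloxy) analogue of 14 (mixture at C2 and C3) | CC(C)=CCC[C@@]([C@@H](CC(OC)OC)C=O)(C)CC(OC(=O)C(C)(C)C)C(CO[Si](C(C)C)(C(C)C)C(C)C)C(=O)OC
F3 | step 12 | enone: 2,3-dihydro-3-(2,2-dimethylpropanoyloxy) analogue of 16 (mixture at C2 and C3) | CC(C)=CCC[C@@]([C@@H](CC(OC)OC)/C=C/C(C)=O)(C)CC(OC(=O)C(C)(C)C)C(CO[Si](C(C)C)(C(C)C)C(C)C)C(=O)OC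
F4 | step 12 | acid: 2,3-dihydro-3-(2,2-dimethylpropanoyloxy) analogue of 17 (mixture at C2 and C3) | CC(C)=CCC[C@@]([C@@H](CC(OC)OC)/C=C/C(C)=O)(C)CC(OC(=O)C(C)(C)C)C(CO[Si](C(C)C)(C(C)C)C(C)C)C(=O)O
F5 | step 12 | saturated selenoester: 2,3-dihydro-3-(2,2-dimethylpropanoyloxy) analogue of 18 (mixture at C2 and C3) | CC(C)=CCC[C@@]([C@@H](CC(OC)OC)/C=C/C(C)=O)(C)CC(OC(=O)C(C)(C)C)C(CO[Si](C(C)C)(C(C)C)C(C)C)C(=O)[Se]c1ccccc1
F6 | step 12 | β-pivaloyloxy cycloheptanone: 2,3-dihydro-3-(2,2-dimethylpropanoyloxy) analogue of 19 (mixture at C2 and C3) | CC(C)=CCC[C@@]1(C)CC(OC(=O)C(C)(C)C)C(CO[Si](C(C)C)(C(C)C)C(C)C)C(=O)[C@@H](CC(C)=O)[C@@H]1CC(OC)OC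
F7 | step 14 | 1-chloroalkyl ester: 1-chloro-2-(ring C6)ethyl 3-methylbut-2-enoate derived from 20 (mixture at the CHCl carbon) | CC(C)=CCC[C@@]1(C)CC=C(CO[Si](C(C)C)(C(C)C)C(C)C)C(=O)[C@@H](CC(C)=O)[C@@H]1CC(Cl)OC(=O)C=C(C)C
F8 | step 3 | trimethylsilyl ketene acetal of 4 (side chain cis to O–Si) | CC(C)=CCC/C(C)=C/CO/C(O[Si](C)(C)C)=C/CC(OC)OC
F9 | step 3 | racemic (2R*,3S*)-2-(2,2-dimethoxyethyl)-3-ethenyl-3,7-dimethyloct-6-enoic acid (one enantiomer drawn) | CC(C)=CCC[C@@]([C@@H](CC(OC)OC)C(=O)O)(C)C=C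
F10 | step 3 | (4S)-4-benzyl-3-[(2R,3S)-2-(2,2-dimethoxyethyl)-3-ethenyl-3,7-dimethyloct-6-enoyl]oxazolidin-2-one | CC(C)=CCC[C@@]([C@@H](CC(OC)OC)C(=O)N1[C@@H](Cc2ccccc2)COC1=O)(C)C=C
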